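**Plan**
Numbering (icetexane): ring A = C1–C5, C10; ring B = C5–C10, C20 (seven-membered); ring C = C8, C9, C11–C14 (the quinone); an oxygen bridges C10 and the hemiketal carbon C7.
Retrosynthesis: the quinone is taken back to its 11,14-dimethyl ether; then C7–C8 is cut (aryl bromide plus a cis-fused γ-lactone that carries O10); then ring C is contracted to a 4-alkenyl-4-hydroxycyclobutenone; last, C9–C11 (vinyllithium plus cyclobutenedione) and C10–C20 (2-bromoallylation of a ketone) are cut.
Enabling feature: C11 and C14 are para carbonyl carbons flanking the C12–OMe/C13–i-Pr pair, so C11–C12–C13–C14 is a squarate-derived cyclobutenone in disguise and C9=C8 is an alkenyl group on its carbinol carbon; O10 and C7 are 1,4-related, so one five-membered lactol/lactone ring can carry both.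
Forward: ring A is bought; ring C is grown from the four-membered ring by thermal, strain-releasing ring expansion; ring B and the oxygen bridge close together when a C8 aryllithium attacks the lactone.
Stereochemistry: C5 by palladium-catalysed asymmetric allylation; C10 relayed from C5 by equatorial attack on the C10 ketone; C7 fixed by the bridge.

Key step: step 7

Remark: the (R,R)-ligand in step 2 is assumed to deliver the (S)-ketone; if the sense is the opposite, the enantiomeric ligand is used and nothing else changes.
Remark: compounds 8, 9 and 13–20 are mixtures at the acetal carbon (C7), and 14 also at its carbinol carbon; all these centres are erased later, so the mixtures converge.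

Step 1
Reactants: 1 3-methylcyclohex-2-en-1-one
Product: 3 allyl 3,3-dimethylcyclohex-1-en-1-yl carbonate, via lithium enolate 2 (not isolated)
Conditions: Me2CuLi (from CuI and 2 MeLi), Et2O, 0 °C; then TMEDA, ClCO2CH2CH=CH2, THF, −78 °C to 0 °C
Reagents that add atoms: lithium dimethylcuprate, [Li+].C[Cu-]C; allyl chloroformate, C=CCOC(Cl)=O
Why: Cuprate 1,4-addition creates the C4 gem-dimethyl carbon and gives the enolate regiospecifically toward it, and chloroformates should acylate lithium enolates on oxygen in THF/TMEDA (conjugate addition with enolate O-trapping).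

Step 2
Reactants: 3 allyl 3,3-dimethylcyclohex-1-en-1-yl carbonate
Product: 4 (S)-2-allyl-3,3-dimethylcyclohexan-1-one
Conditions: Pd2(dba)3·CHCl3 (2.5 mol %), (R,R)-11,12-bis[2-(diphenylphosphino)benzamido]-9,10-dihydro-9,10-ethanoanthracene (5.5 mol %), 1,4-dioxane, 23 °C
Reagents that add atoms: none
Why: Decarboxylative asymmetric allylic alkylation (Tsuji–Trost type): zerovalent palladium ionises the carbonate to a π-allylpalladium/enolate pair, CO2 is lost and C–C bond formation inside the chiral ligand pocket sets the tertiary C5 stereocentre under neutral conditions that should not racemise it.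

Step 3
Reactants: 4 (S)-2-allyl-3,3-dimethylcyclohexan-1-one; 5 2,3-dibromopropene
Product: 7 (1S,2S)-2-allyl-1-(2-bromoprop-2-en-1-yl)-3,3-dimethylcyclohexan-1-ol, via (2-bromoallyl)zinc bromide 6 (not isolated)
Conditions: Zn dust (activated), THF, 0 °C to rt (Barbier mode); sat. aq. NH4Cl
Reagents that add atoms: none
Why: Barbier-type zinc allylation; the axial C4 methyl group blocks the axial trajectory, so the reagent should attack C10 equatorially, which places C20 trans to the equatorial C5 allyl group and the hydroxyl cis to it, trans-diaxial to H5 (C10 set by substrate control from C5).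

Step 4
Reactants: 7 (1S,2S)-2-allyl-1-(2-bromoprop-2-en-1-yl)-3,3-dimethylcyclohexan-1-ol
Product: 9 (3aS,7aS)-7a-(2-bromoprop-2-en-1-yl)-2-methoxy-4,4-dimethyloctahydro-1-benzofuran (methyl acetal; both anomers), via lactol 8 (not isolated)
Conditions: O3 (1 equiv, indicator end point), CH2Cl2–MeOH, −78 °C; Me2S, −78 °C to rt; then PPTS (cat.), MeOH, 3 Å MS, rt
Reagents that add atoms: ozone, [O-][O+]=O (hydroxyl oxygen of lactol 8); methanol, CO (methoxy group of 9)
Why: Chemoselective ozonolysis of the electron-rich monosubstituted alkene in the presence of the electron-poor 2-bromoalkene; the γ-hydroxy aldehyde closes at once to the lactol because O10 and C6 are cis, and Fischer-type acetalisation caps it as a ring that masks both the C10 hydroxyl and C7.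

Step 5
Reactants: 10 dimethyl squarate (3,4-dimethoxycyclobut-3-ene-1,2-dione)
Product: 12 3-isopropyl-4-methoxycyclobut-3-ene-1,2-dione, via magnesium alkoxide 11 (not isolated)
Conditions: i-PrMgCl, THF, −78 °C; then (CF3CO)2O, −78 °C to rt; aq. NaHCO3
Reagents that add atoms: isopropylmagnesium chloride, CC(C)[Mg]Cl; water, O
Why: 1,2-Addition of the Grignard reagent to one squarate carbonyl, then trifluoroacetylation and ionisation of the tertiary carbinol and hydrolysis of the methoxy-stabilised cation (squarate addition–rearrangement).

Step 6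
Reactants: 9 methyl acetal; 12 3-isopropyl-4-methoxycyclobut-3-ene-1,2-dione
Product: 14 4-hydroxy-2-isopropyl-3-methoxy-4-{3-[(3aS,7aS)-2-methoxy-4,4-dimethyloctahydro-1-benzofuran-7a-yl]prop-1-en-2-yl}cyclobut-2-en-1-one, via vinyllithium 13 (not isolated)
Conditions: 9, t-BuLi (2.05 equiv), THF, −78 °C; cannulated into 12 (1.2 equiv), THF, −78 °C; sat. aq. NH4Cl at −78 °C
Reagents that add atoms: none
Why: Bromine–lithium exchange, then 1,2-addition to the ketone-like carbonyl of 12 (the one next to the methoxy-bearing carbon; the other is a vinylogous ester), which decides that the future C11 lies between C12–OMe and C9; the new carbinol stereocentre is uncontrolled and is destroyed in step 7.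

Step 7
Reactants: 14 4-alkenyl-4-hydroxycyclobutenone
Product: 17 2-isopropyl-3-methoxy-5-{[(3aS,7aS)-2-methoxy-4,4-dimethyloctahydro-1-benzofuran-7a-yl]methyl}benzene-1,4-diol, via dienylketene 15 (not isolated), via cyclohexa-2,4-dienone 16 (not isolated)
Conditions: degassed p-xylene (0.02 M), 2,6-di-tert-butylpyridine (5 mol %), 138 °C, Ar
Reagents that add atoms: none
Why: Heat opens the strained cyclobutenone by conrotatory 4π electrocyclic ring opening (the C11–C14 bond breaks), the C11 hydroxyl rotating outward and the alkenyl group inward to give the (Z)-dienylketene 15. Disrotatory 6π electrocyclisation then joins the ketene carbon C14 to the terminal alkene carbon C8 and closes six-membered ring C as dienone 16, and enolisation aromatises it to hydroquinone 17, so the four-membered ring has grown by C9 and C8. The closest known reaction type is the Moore-type thermal ring expansion of 4-alkenyl-4-hydroxycyclobutenones to hydroquinones. No stereocentre is formed and C5 and C10 are not touched. The selectivity needed is regiochemical (C11 between C12–OMe and C9, C14 between C13–i-Pr and C8); it is fixed by the site of addition in step 6 together with the torquoselectivity imposed by the hydroxyl donor, while high dilution and the unhindered CH2 terminus should favour cyclisation over ketene dimerisation and the acid-free medium should keep the acetal from ionising toward the free C8 position.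

Step 8
Reactants: 17 hydroquinone
Product: 18 (3aS,7aS)-7a-(4-isopropyl-2,3,5-trimethoxybenzyl)-2-methoxy-4,4-dimethyloctahydro-1-benzofuran
Conditions: MeI, K2CO3, degassed DMF, rt to 40 °C, Ar
Reagents that add atoms: iodomethane, CI
Why: Williamson ether synthesis on both phenols protects the air-sensitive hydroquinone as the dimethyl ether, which tolerates the organolithium chemistry of step 11 and is the direct precursor of the quinone.

Step 9
Reactants: 18 trimethoxyarene
Product: 19 (3aS,7aS)-7a-(2-bromo-4-isopropyl-3,5,6-trimethoxybenzyl)-2-methoxy-4,4-dimethyloctahydro-1-benzofuran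
Conditions: NBS, DMF, 0 °C, dark
Reagents that add atoms: N-bromosuccinimide, BrN1C(=O)CCC1=O
Why: Electrophilic aromatic bromination at C8, the only free ring position and ortho/para to two methoxy groups; the bromine is the handle for step 11 and blocks C8 against Friedel–Crafts capture of a C7 oxocarbenium ion in step 10.

Step 10
Reactants: 19 aryl bromide
Product: 21 (3aS,7aS)-7a-(2-bromo-4-isopropyl-3,5,6-trimethoxybenzyl)-4,4-dimethylhexahydro-1-benzofuran-2(3H)-one, via lactol 20 (not isolated)
Conditions: 1 M aq. HCl–THF, rt; extractive work-up; then (n-Pr4N)RuO4 (5 mol %), NMO, 4 Å MS, CH2Cl2, rt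
Reagents that add atoms: water, O
Why: Acetal hydrolysis followed by Ley–Griffith oxidation of the lactol raises C7 to the carboxyl level as the cis-fused γ-lactone without touching the electron-rich arene.

Step 11
Reactants: 21 bromo lactone
Product: 23 the (5S,7S,10S) bridged hemiketal, that is komaroviquinone with ring C as the 11,12,14-trimethoxyarene, via aryllithium 22 (not isolated)
Conditions: t-BuLi (2.1 equiv), THF, −100 °C to −78 °C; sat. aq. NH4Cl
Reagents that add atoms: none
Why: Parham cyclisation: bromine–lithium exchange and 7-exo-trig addition of the C8 aryllithium to the lactone carbonyl close ring B, and the tetrahedral adduct is itself the bridged hemiketal; C7 is set by the tether, because the aryl group hangs from C20 and can reach only the lactone face that carries C20 and H5.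

Step 12
Reactants: 23 trimethoxyarene hemiketal
Product: 24 komaroviquinone
Conditions: (NH4)2Ce(NO3)6 (2.5 equiv), MeCN–H2O, 0 °C
Reagents that add atoms: water, O
Why: Oxidative demethylation of the para-dimethoxyarene by tetravalent cerium (two one-electron oxidations, ipso attack of water, loss of methanol) should give the para-quinone across C11/C14 and keep the C12 methoxy group, whose loss would require the less stable ortho-quinone; C5, C7 and C10 are not affected.

**Compound list**
1 | 3-methylcyclohex-2-en-1-one | CC1=CC(=O)CCC1 | starting material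
2 | lithium 3,3-dimethylcyclohex-1-en-1-olate | [Li]OC1=CC(C)(C)CCC1 | intermediate (not isolated)
3 | allyl 3,3-dimethylcyclohex-1-en-1-yl carbonate | C=CCOC(=O)OC1=CC(C)(C)CCC1 | intermediate
4 | (S)-2-allyl-3,3-dimethylcyclohexan-1-one | O=C1CCCC(C)(C)[C@@H]1CC=C | intermediate
5 | 2,3-dibromopropene | C=C(Br)CBr | starting material
6 | (2-bromoprop-2-en-1-yl)zinc bromide | C=C(Br)C[Zn]Br | intermediate (not isolated)
7 | (1S,2S)-2-allyl-1-(2-bromoprop-2-en-1-yl)-3,3-dimethylcyclohexan-1-ol | C=C(Br)C[C@@]1(O)CCCC(C)(C)[C@@H]1CC=C | intermediate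
8 | (3aS,7aS)-7a-(2-bromoprop-2-en-1-yl)-4,4-dimethyloctahydro-1-benzofuran-2-ol (lactol) | C=C(Br)C[C@@]12CCCC(C)(C)[C@@H]1CC(O)O2 | intermediate (not isolated)
9 | (3aS,7aS)-7a-(2-bromoprop-2-en-1-yl)-2-methoxy-4,4-dimethyloctahydro-1-benzofuran | C=C(Br)C[C@@]12CCCC(C)(C)[C@@H]1CC(OC)O2 | intermediate
10 | dimethyl squarate | COC1=C(OC)C(=O)C1=O | starting material
11 | chloromagnesium alkoxide of 4-hydroxy-4-isopropyl-2,3-dimethoxycyclobut-2-en-1-one | COC1=C(OC)C(O[Mg]Cl)(C(C)C)C1=O | intermediate (not isolated)
12 | 3-isopropyl-4-methoxycyclobut-3-ene-1,2-dione | COC1=C(C(C)C)C(=O)C1=O | intermediate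
13 | vinyllithium from 9 (lithium in place of bromine) | C=C([Li])C[C@@]12CCCC(C)(C)[C@@H]1CC(OC)O2 | intermediate (not isolated)
14 | 4-hydroxy-2-isopropyl-3-methoxy-4-{3-[(3aS,7aS)-2-methoxy-4,4-dimethyloctahydro-1-benzofuran-7a-yl]prop-1-en-2-yl}cyclobut-2-en-1-one | COC1=C(C(C)C)C(=O)C1(O)C(=C)C[C@@]23CCCC(C)(C)[C@@H]2CC(OC)O3 | intermediate
15 | (Z)-dienylketene from ring opening of 14 | O=C=C(C(C)C)/C(OC)=C(O)\C(=C)C[C@@]12CCCC(C)(C)[C@@H]1CC(OC)O2 | intermediate (not isolated)
16 | 4-hydroxy-6-isopropyl-5-methoxycyclohexa-2,4-dien-1-one carrying the ring A side chain at C3 | O=C1CC(C[C@@]23CCCC(C)(C)[C@@H]2CC(OC)O3)=C(O)C(OC)=C1C(C)C | intermediate (not isolated)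
17 | 2-isopropyl-3-methoxy-5-{[(3aS,7aS)-2-methoxy-4,4-dimethyloctahydro-1-benzofuran-7a-yl]methyl}benzene-1,4-diol | COc1c(O)c(C[C@@]23CCCC(C)(C)[C@@H]2CC(OC)O3)cc(O)c1C(C)C | intermediate
18 | (3aS,7aS)-7a-(4-isopropyl-2,3,5-trimethoxybenzyl)-2-methoxy-4,4-dimethyloctahydro-1-benzofuran | COc1c(OC)c(C[C@@]23CCCC(C)(C)[C@@H]2CC(OC)O3)cc(OC)c1C(C)C | intermediate
19 | (3aS,7aS)-7a-(2-bromo-4-isopropyl-3,5,6-trimethoxybenzyl)-2-methoxy-4,4-dimethyloctahydro-1-benzofuran | COc1c(OC)c(C[C@@]23CCCC(C)(C)[C@@H]2CC(OC)O3)c(Br)c(OC)c1C(C)C | intermediate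
20 | lactol of 19 (OH in place of the acetal OMe) | COc1c(OC)c(C[C@@]23CCCC(C)(C)[C@@H]2CC(O)O3)c(Br)c(OC)c1C(C)C | intermediate (not isolated)
21 | (3aS,7aS)-7a-(2-bromo-4-isopropyl-3,5,6-trimethoxybenzyl)-4,4-dimethylhexahydro-1-benzofuran-2(3H)-one | COc1c(OC)c(C[C@@]23CCCC(C)(C)[C@@H]2CC(=O)O3)c(Br)c(OC)c1C(C)C | intermediate
22 | aryllithium from 21 (lithium at C8) | COc1c(OC)c(C[C@@]23CCCC(C)(C)[C@@H]2CC(=O)O3)c([Li])c(OC)c1C(C)C | intermediate (not isolated)
23 | (5S,7S,10S)-hemiketal with 11,12,14-trimethoxy ring C | COc1c(C(C)C)c(OC)c2c(C[C@@]34CCCC(C)(C)[C@@H]3C[C@]2(O)O4)c1OC | intermediate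
24 | komaroviquinone | COC1=C(C(C)C)C(=O)C2=C(C[C@@]34CCCC(C)(C)[C@@H]3C[C@]2(O)O4)C1=O | target

**Step count**
Total: 12 steps. Longest linear sequence: 11 steps (steps 1–4 and 6–12); step 5 is a one-step side branch.

**Steps most likely to fail**

Step 11. Proton transfer from the lactone α-CH2 (C6) to the C8 aryllithium may outrun the seven-membered ring closure, leaving debrominated lactone. The fallback sets out from 19 and closes ring B at the aldehyde oxidation level, where carbonyl addition is much faster. Aqueous HCl in THF gives lactol 20, now isolated. MeLi (1 equiv) followed by t-BuLi (2 equiv) in THF at −78 °C should exchange the bromine and add the aryllithium to the open hydroxy-aldehyde form, giving the ring B diol F1 as a mixture of C7 epimers. Dess–Martin periodinane oxidises the benzylic alcohol to the aryl ketone, which closes onto the C10 hydroxyl, and the route is rejoined at 23.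

Step 2. Enantioselectivity may erode, because alkylation at an enolate carbon next to the quaternary C4 is slow and enolate exchange or proton transfer can compete. The fallback sets out from 1. Enolate 2 is trapped with allyl bromide to give the racemic ketone F2. Reduction with catalytic (S)-2-methyl-CBS-oxazaborolidine and BH3·SMe2 delivers hydride under catalyst control to both enantiomers. The (S)-ketone should give the cis alcohol (1R,2S)-2-allyl-3,3-dimethylcyclohexan-1-ol F3 by the unhindered equatorial path, and the (R)-ketone the trans alcohol (1R,2R)-2-allyl-3,3-dimethylcyclohexan-1-ol F4 by the blocked axial path, so the two are separable diastereomers and also differ in rate. Oxidation of F3 with Dess–Martin periodinane returns to 4.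

Step 3. The 2-bromoallylzinc species may collapse to allene by β-elimination faster than it adds to the hindered ketone. The fallback sets out from 4. Propargyl bromide and Zn in THF (Barbier) should give, with the same equatorial bias, the homopropargylic alcohol (1S,2S)-2-allyl-3,3-dimethyl-1-(prop-2-yn-1-yl)cyclohexan-1-ol F5. Markovnikov hydrobromination of the terminal alkyne with tetraethylammonium hydrogen dibromide in CH2Cl2 then gives the 2-bromoalkene, and the route is rejoined at 7.

**Further compounds**
F1 | step 11 | (5S,10S)-7,10-diol: benzo-fused seven-membered ring B with C7–OH (both epimers), C10–OH and 11,12,14-trimethoxy ring C | COc1c(C(C)C)c(OC)c2c(C[C@@]3(O)CCCC(C)(C)[C@@H]3CC2O)c1OC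
F2 | step 2 | rac-2-allyl-3,3-dimethylcyclohexan-1-one | O=C1CCCC(C)(C)C1CC=C
F3 | step 2 | (1R,2S)-2-allyl-3,3-dimethylcyclohexan-1-ol | O[C@@H]1CCCC(C)(C)[C@@H]1CC=C
F4 | step 2 | (1R,2R)-2-allyl-3,3-dimethylcyclohexan-1-ol | O[C@@H]1CCCC(C)(C)[C@H]1CC=C
F5 | step 3 | (1S,2S)-2-allyl-3,3-dimethyl-1-(prop-2-yn-1-yl)cyclohexan-1-ol | C#CC[C@@]1(O)CCCC(C)(C)[C@@H]1CC=C
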